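Shanciol B is a 2,3-trans flavan-3-ol. In ring A the C4 methylene sits on C4a, between C8a–O1 and the chain-bearing C5 and para to C7–OMe. A 5-substituted 3-methoxycyclohex-2-enone carries this pattern in dearomatised form (C=O = C8a, α′-CH2 = C4a), so no arene regiochemistry has to be solved.
Key disconnections are C4–C4a (α′-aldol to an α,β-epoxy aldehyde) and O1–C2 (6-endo opening of the aryl epoxide by the C8a oxygen). Loss of one water in the same flask aromatises ring A and leaves C4 as CH2.
Fragment 1 (rings A and D) comes from Heck arylation of allyl alcohol, Wittig enone synthesis, malonate annulation with decarboxylation, and O-methylation. Fragment 2 (ring B, C2–C4) comes from pivaloylation and organocatalytic epoxidation of coniferaldehyde, which sets C3 and, before inversion, C2.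
Ring order: rings B and D are bought, the ring A carbocycle is built in step 3, and ring C is closed while ring A aromatises in step 7. Reductive depivaloylation and hydrogenolysis finish the route.

Key step: step 7

Assumption: flavan numbering (O1, C2–C4, C4a, C5–C8, C8a; ring B on C2, ring D at the end of the C5 chain) is used for all intermediates, and the sense of induction in step 6 follows the steric-shielding model of diarylprolinol silyl ethers (the (S)-catalyst gives the (2S,3R)-epoxy aldehyde, so the (R)-catalyst is used), to be confirmed by reducing a sample to the epoxy alcohol and comparing it with material from a Sharpless epoxidation.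

Step 1
Reactants: 1 1-(benzyloxy)-3-iodobenzene; 2 prop-2-en-1-ol (allyl alcohol)
Product: 3 3-[3-(benzyloxy)phenyl]propanal
Conditions: Pd(OAc)2 (2 mol%), NaHCO3, nBu4NCl, DMF, 40 °C
Reagents that add atoms: none
Why: Heck arylation of allyl alcohol under phase-transfer conditions, in which carbopalladation places the aryl group on the terminal carbon, β-hydride elimination runs toward the carbinol carbon and the enol tautomerises to the saturated aldehyde, the benzyl ether being inert.

Step 2
Reactants: 3 3-[3-(benzyloxy)phenyl]propanal; 4 1-(triphenyl-λ5-phosphanylidene)propan-2-one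
Product: 5 (3E)-6-[3-(benzyloxy)phenyl]hex-3-en-2-one
Conditions: CH2Cl2, reflux
Reagents that add atoms: none
Why: Wittig olefination with a stabilised acyl ylide, which reacts cleanly with an unhindered aliphatic aldehyde and should give the E-enone.

Step 3
Reactants: 5 (3E)-6-[3-(benzyloxy)phenyl]hex-3-en-2-one; 6 dimethyl malonate
Product: 9 5-{2-[3-(benzyloxy)phenyl]ethyl}cyclohexane-1,3-dione, via keto ester 7 (not isolated), via keto acid 8 (not isolated)
Conditions: NaOMe, MeOH, reflux; then aq NaOH, reflux; then aq HCl to pH 1, reflux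
Reagents that add atoms: none
Why: Michael addition of sodium dimethyl malonate to the enone and Dieckmann-type closure of the methyl ketone enolate onto an ester build the ring A carbocycle, and saponification with decarboxylation of the β-keto acid removes the spare ester, the classical route to 5-alkylcyclohexane-1,3-diones.

Step 4
Reactants: 9 5-{2-[3-(benzyloxy)phenyl]ethyl}cyclohexane-1,3-dione
Product: 10 rac-5-{2-[3-(benzyloxy)phenyl]ethyl}-3-methoxycyclohex-2-en-1-one
Conditions: MeOH, 4-MeC6H4SO3H·H2O (5 mol%), 3 Å MS, reflux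
Reagents that add atoms: methanol, CO
Why: Acid-catalysed enol etherification of a cyclic 1,3-dione (vinylogous Fischer esterification), in which the two possible enol ethers of the symmetric dione are enantiomers, so one racemic constitution results, and the racemate suffices because C5 becomes sp2 in step 7.

Step 5
Reactants: 11 coniferaldehyde
Product: 12 2-methoxy-4-[(1E)-3-oxoprop-1-en-1-yl]phenyl 2,2-dimethylpropanoate
Conditions: pivaloyl chloride, Et3N, 4-(dimethylamino)pyridine (5 mol%), CH2Cl2, 0 °C to rt
Reagents that add atoms: pivaloyl chloride, CC(C)(C)C(=O)Cl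
Why: O-acylation of the phenol under nucleophilic catalysis gives a hindered ester that should resist the amine catalyst, H2O2 and the lithium enolate to come, and it lowers the donor power of ring B so that the benzylic epoxide can be handled.

Step 6
Reactants: 12 2-methoxy-4-[(1E)-3-oxoprop-1-en-1-yl]phenyl 2,2-dimethylpropanoate
Product: 13 (2R,3S)-3-[3-methoxy-4-(pivaloyloxy)phenyl]oxirane-2-carbaldehyde
Conditions: (R)-2-{bis[3,5-bis(trifluoromethyl)phenyl][(trimethylsilyl)oxy]methyl}pyrrolidine (10 mol%), 35% aq H2O2 (1.3 equiv), CH2Cl2, rt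
Reagents that add atoms: hydrogen peroxide, OO
Why: Iminium–enamine organocatalytic epoxidation of an enal (amine-catalysed Weitz–Scheffer type), in which the C(Ar)2OSiMe3 group of the (R)-catalyst shields the Si face at the β-carbon of the s-trans E-iminium ion, hydrogen peroxide adds to the Re face and the enamine closes onto oxygen, which should give the trans (2R,3S)-epoxide whose carbons become C3 (retained) and C2 (later inverted).

Step 7
Reactants: 10 rac-5-{2-[3-(benzyloxy)phenyl]ethyl}-3-methoxycyclohex-2-en-1-one; 13 (2R,3S)-3-[3-methoxy-4-(pivaloyloxy)phenyl]oxirane-2-carbaldehyde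
Product: 17 (2R,3S)-shanciol B 4'-pivalate 3''-benzyl ether, via lithium dienolate 14 (not isolated), via aldol adduct 15 (not isolated), via dihydrochromenediol 16 (not isolated)
Conditions: 10 (1.25 equiv), LiN(iPr)2 (1.2 equiv), THF, −78 °C; 13 (1.0 equiv), −78 °C; AcOH quench at −78 °C, aqueous wash, solvent swap without purification; (1S)-camphor-10-sulfonic acid (0.3 equiv), 4 Å MS, ClCH2CH2Cl (0.01 M), 0 to 60 °C
Reagents that add atoms: none
Why: Proposed new method: LiN(iPr)2 deprotonates the vinylogous ester 10 only at the α′ methylene (future C4a), and dienolate 14 adds to the aldehyde of 13 to make C4–C4a; the centres at C4, C4a and C5 of aldol 15 need no control because all three are erased. Camphorsulfonic acid should engage the aryl epoxide faster than it dehydrates a β-hydroxy ketone, so ring C is expected to close first, the electron-rich C8a oxygen of the vinylogous ester attacking the protonated epoxide at benzylic C2 in a 6-endo-tet mode (O1–C2) and loss of H-4a giving dienol ether 16, while any 15 that dehydrates and aromatises first reaches the same bond through its C8a phenol. In 16 the C4 hydroxyl is pushed out vinylogously by O1 and by the C7 methoxy group, loss of H-6 gives an isotoluene-type triene, and protonation at C4 followed by loss of H-5 delivers aromatic ring A with C4 as CH2, so that 15 minus one water equals 17 and no redox reagent is needed. C2 is created by inversion at the benzylic epoxide carbon, which turns the trans epoxide into the 2,3-trans (2R,3S) product, and C3 keeps its C–O bond from step 6; the pivalate holds ring B back from free ionisation at C2 that would erode this. The step needs reaction at C4a and not at C6 or C8, which kinetic α′-enolisation secures, and 6-endo instead of 5-exo opening, which benzylic stabilisation at C2 and the electron-poor C4 carbinol next to C3 secure. Closest known reaction types are α′-aldol additions of 3-alkoxycyclohexenones, carbonyl participation in the acid-induced opening of epoxy ketones, 6-endo cyclisation of 2-(aryloxiranylmethyl)phenols to flavan-3-ols and isoaromatisation of 6-alkylidenecyclohexenones to 2-alkylphenols; their union in one flask is untested.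

Step 8
Reactants: 17 (2R,3S)-shanciol B 4'-pivalate 3''-benzyl ether
Product: 18 (2R,3S)-shanciol B 3''-benzyl ether
Conditions: iBu2AlH (4 equiv), CH2Cl2, −78 °C; then aq potassium sodium tartrate
Reagents that add atoms: none
Why: Reductive cleavage of the aryl pivalate by hydride addition to the ester carbonyl, preferred to alkoxide methanolysis because a free 4'-phenoxide in base can expel O1 as a quinone methide and epimerise C2, whereas the aluminium phenoxide at −78 °C should leave both stereocentres and the benzyl ether untouched.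

Step 9
Reactants: 18 (2R,3S)-shanciol B 3''-benzyl ether
Product: 19 shanciol B
Conditions: H2 (1 atm), Pd/C (10 wt%), EtOAc–MeOH, rt
Reagents that add atoms: none
Why: Catalytic hydrogenolysis of the aryl benzyl ether, the usual last step of flavan-3-ol syntheses, in which the primary benzylic C–O bond is cleaved much faster than the secondary C2–O1 bond inside ring C, so neither stereocentre is touched.

Compound list
1 | 1-(benzyloxy)-3-iodobenzene | Ic1cccc(OCc2ccccc2)c1 | starting material
2 | prop-2-en-1-ol (allyl alcohol) | C=CCO | starting material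
3 | 3-[3-(benzyloxy)phenyl]propanal | O=CCCc1cccc(OCc2ccccc2)c1 | intermediate
4 | 1-(triphenyl-λ5-phosphanylidene)propan-2-one | CC(=O)C=P(c1ccccc1)(c1ccccc1)c1ccccc1 | starting material
5 | (3E)-6-[3-(benzyloxy)phenyl]hex-3-en-2-one | CC(=O)/C=C/CCc1cccc(OCc2ccccc2)c1 | intermediate
6 | dimethyl malonate | COC(=O)CC(=O)OC | starting material
7 | methyl 2-{2-[3-(benzyloxy)phenyl]ethyl}-4,6-dioxocyclohexane-1-carboxylate (racemic, present as its sodium enolate) | COC(=O)C1C(CCc2cccc(OCc3ccccc3)c2)CC(=O)CC1=O | intermediate
8 | 2-{2-[3-(benzyloxy)phenyl]ethyl}-4,6-dioxocyclohexane-1-carboxylic acid (racemic) | OC(=O)C1C(CCc2cccc(OCc3ccccc3)c2)CC(=O)CC1=O | intermediate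
9 | 5-{2-[3-(benzyloxy)phenyl]ethyl}cyclohexane-1,3-dione | O=C1CC(=O)CC(CCc2cccc(OCc3ccccc3)c2)C1 | intermediate
10 | rac-5-{2-[3-(benzyloxy)phenyl]ethyl}-3-methoxycyclohex-2-en-1-one | COC1=CC(=O)CC(CCc2cccc(OCc3ccccc3)c2)C1 | intermediate
11 | coniferaldehyde, (2E)-3-(4-hydroxy-3-methoxyphenyl)prop-2-enal | COc1cc(/C=C/C=O)ccc1O | starting material
12 | 2-methoxy-4-[(1E)-3-oxoprop-1-en-1-yl]phenyl 2,2-dimethylpropanoate | COc1cc(/C=C/C=O)ccc1OC(=O)C(C)(C)C | intermediate
13 | (2R,3S)-3-[3-methoxy-4-(pivaloyloxy)phenyl]oxirane-2-carbaldehyde (trans epoxide) | O=C[C@@H]1O[C@H]1c1ccc(OC(=O)C(C)(C)C)c(OC)c1 | intermediate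
14 | cross-conjugated lithium dienolate of 10 (O− on C8a, double bonds C8a=C4a and C7=C8; racemic) | [Li+].COC1=CC([O-])=CC(CCc2cccc(OCc3ccccc3)c2)C1 | intermediate
15 | 5-{2-[3-(benzyloxy)phenyl]ethyl}-6-{hydroxy[(2S,3S)-3-(3-methoxy-4-pivaloyloxyphenyl)oxiran-2-yl]methyl}-3-methoxycyclohex-2-en-1-one, mixture of isomers at C4, C4a and C5, epoxide geometry as in 13 | COC1=CC(=O)C(C(O)[C@@H]2O[C@H]2c2ccc(OC(=O)C(C)(C)C)c(OC)c2)C(CCc2cccc(OCc3ccccc3)c2)C1 | intermediate
16 | 4-[(2R,3S)-5-{2-[3-(benzyloxy)phenyl]ethyl}-3,4-dihydroxy-7-methoxy-3,4,5,6-tetrahydro-2H-chromen-2-yl]-2-methoxyphenyl 2,2-dimethylpropanoate, mixture at C4 and C5 | COC1=CC2=C(C(CCc3cccc(OCc4ccccc4)c3)C1)C(O)[C@H](O)[C@@H](c1ccc(OC(=O)C(C)(C)C)c(OC)c1)O2 | intermediate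
17 | 4-[(2R,3S)-5-{2-[3-(benzyloxy)phenyl]ethyl}-3-hydroxy-7-methoxy-3,4-dihydro-2H-chromen-2-yl]-2-methoxyphenyl 2,2-dimethylpropanoate (shanciol B 4'-pivalate 3''-benzyl ether) | COc1cc(CCc2cccc(OCc3ccccc3)c2)c2c(c1)O[C@H](c1ccc(OC(=O)C(C)(C)C)c(OC)c1)[C@@H](O)C2 | intermediate
18 | (2R,3S)-5-{2-[3-(benzyloxy)phenyl]ethyl}-2-(4-hydroxy-3-methoxyphenyl)-7-methoxy-3,4-dihydro-2H-chromen-3-ol | COc1cc(CCc2cccc(OCc3ccccc3)c2)c2c(c1)O[C@H](c1ccc(O)c(OC)c1)[C@@H](O)C2 | intermediate
19 | shanciol B, (2R,3S)-2-(4-hydroxy-3-methoxyphenyl)-5-[2-(3-hydroxyphenyl)ethyl]-7-methoxy-3,4-dihydro-2H-chromen-3-ol | COc1cc(CCc2cccc(O)c2)c2c(c1)O[C@H](c1ccc(O)c(OC)c1)[C@@H](O)C2 | target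

Total step count: 9. Longest linear sequence: 7 (steps 1, 2, 3, 4, 7, 8, 9).

Steps most likely to fail

1. Step 7 (Proposed new method).
- If the quench is late, the epoxide may migrate in the lithium aldolate (Payne-type).
- In the acid stage the epoxide may rearrange by hydride shift (Meinwald-type), or be opened intermolecularly before O1 arrives.
- The C4 cation may lose H-3, leaving ring A dihydro, or be captured by the electron-rich ring A of product already formed.
- The released water may hydrolyse the enol ether.

The fallback uses isolated, known reactions and gives up redox neutrality. It sets out from 13 and 10 and comes back at 17. NaBH4 in MeOH at 0 °C reduces 13 to the (2S,3S)-epoxy alcohol F1, and I2, PPh3 and imidazole convert it into the epoxy iodide F2. Dienolate 14, made from 10 as in step 7, is alkylated with F2 (Stork–Danheiser α′-alkylation) to give the 6-(oxiranylmethyl) enone F3, which already carries C4 as CH2. LiN(iPr)2 and then PhSeBr at −78 °C give the C4a selenide F4. H2O2 with pyridine triggers selenoxide syn-elimination toward H-5, and the resulting cyclohexadienone tautomerises to the epoxy phenol F5. Catalytic (1S)-camphor-10-sulfonic acid in CH2Cl2 at 0 °C then effects the known 6-endo opening at C2 with inversion and gives 17.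

2. Step 6. Facial or trans/cis selectivity may be incomplete, the activated aryl ester may transfer its acyl group to the amine catalyst, and the epoxy aldehyde may decompose during purification. The fallback sets out from 12 and comes back at 13. Luche reduction (NaBH4, CeCl3·7H2O, MeOH, 0 °C) gives the allylic alcohol, coniferyl alcohol 4-O-pivalate F6. Sharpless asymmetric epoxidation (Ti(OiPr)4, L-(+)-diethyl tartrate, tBuOOH, 4 Å MS, CH2Cl2, −20 °C) gives the (2S,3S)-epoxy alcohol F1, the compound of the first fallback. Dess–Martin periodinane with NaHCO3 oxidises it to 13. This route also supplies the reference sample for the configurational check.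

3. Step 1. Arylation may compete at the internal alkene carbon and give branched aldehyde, and the product aldehyde may self-condense under the basic conditions. The fallback sets out from 1 and comes back at 3. Negishi coupling of 1 with commercial [2-(1,3-dioxolan-2-yl)ethyl]zinc bromide (Pd(PPh3)4, THF, 50 °C) gives the masked aldehyde, the dioxolane F7. Aqueous HCl in THF at rt releases 3.

Further compounds
F1 | step 7 | 4-[(2S,3S)-3-(hydroxymethyl)oxiran-2-yl]-2-methoxyphenyl 2,2-dimethylpropanoate | OC[C@@H]1O[C@H]1c1ccc(OC(=O)C(C)(C)C)c(OC)c1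
F2 | step 7 | 4-[(2S,3R)-3-(iodomethyl)oxiran-2-yl]-2-methoxyphenyl 2,2-dimethylpropanoate | IC[C@@H]1O[C@H]1c1ccc(OC(=O)C(C)(C)C)c(OC)c1
F3 | step 7 | 5-{2-[3-(benzyloxy)phenyl]ethyl}-3-methoxy-6-{[(2S,3S)-3-(3-methoxy-4-pivaloyloxyphenyl)oxiran-2-yl]methyl}cyclohex-2-en-1-one (mixture at the two ring centres) | COC1=CC(=O)C(C[C@@H]2O[C@H]2c2ccc(OC(=O)C(C)(C)C)c(OC)c2)C(CCc2cccc(OCc3ccccc3)c2)C1
F4 | step 7 | 6-(phenylselanyl) derivative of F3 (selenium on C4a) | COC1=CC(=O)C(C[C@@H]2O[C@H]2c2ccc(OC(=O)C(C)(C)C)c(OC)c2)([Se]c2ccccc2)C(CCc2cccc(OCc3ccccc3)c2)C1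
F5 | step 7 | 4-[(2S,3S)-3-(2-{2-[3-(benzyloxy)phenyl]ethyl}-6-hydroxy-4-methoxybenzyl)oxiran-2-yl]-2-methoxyphenyl 2,2-dimethylpropanoate | COc1cc(O)c(C[C@@H]2O[C@H]2c2ccc(OC(=O)C(C)(C)C)c(OC)c2)c(CCc2cccc(OCc3ccccc3)c2)c1
F6 | step 6 | 4-[(1E)-3-hydroxyprop-1-en-1-yl]-2-methoxyphenyl 2,2-dimethylpropanoate | COc1cc(/C=C/CO)ccc1OC(=O)C(C)(C)C
F7 | step 1 | 2-{2-[3-(benzyloxy)phenyl]ethyl}-1,3-dioxolane | C1COC(CCc2cccc(OCc3ccccc3)c2)O1
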